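**Two constants.** Two constants can be read from the north-west run, and they carry that same flask forward to the asked time.

| setting | north-west | flask |
|---|---|---|
| substrate | 0.67 M | 0.67 M |
| free catalyst | 13 mM | 13 mM |
| remark | the very flask that is asked about, followed so far |  |
| time |  | 2.0 h |

- north-west (time / min: target / %, substrate / %, self-condensation product / %): 1.50: 1.5, 96.4, 0.9; 2.50: 5.1, 94.0, 2.6; 4.00: 6.1, 88.9, 2.1; 6.00: 5.9, 88.2, 5.6; 10.0: 13.8, 80.0, 7.6; 15.0: 19.0, 71.2, 11.0; 20.0: 20.8, 64.2, 12.8

(readings scatter by 1 percentage point)

- a species is counted by the substrate in it: one self-condensation product counts as two

- concentration of target at 2.0 h, in M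
- concentration of substrate at 2.0 h, in M
- concentration of self-condensation product at 2.0 h, in M

**Reading them.** Suppose target forms at a rate proportional to substrate, and self-condensation at a rate proportional to its square, since two substrates must meet. Product then grows against target as substrate over the crossover concentration, the substrate level at which both routes use substrate equally, a selectivity factor with a unit. In the north-west run, target over product at 20.0 min, multiplied by a mean substrate of 0.550 M, reads 0.894 M for this concentration, with the scatter of those readings. Target's own constant reads 0.760 h⁻¹.

**First way.** One first-order constant for all substrate loss, taken from the same reading, leaves 0.0469 M at 2.0 h.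

**Second way.** Integrating both routes leaves 0.0924 M of substrate in the flask, twice as much. Target is the crossover concentration times the logarithm of (crossover plus charge) over (crossover plus remainder), 0.412 M. The rest gives 0.0828 M of product, two substrates each. The first way cheats: its constant holds the product route at 0.615 of target's, whereas this reckoning has 0.103 by the asked time.

**The forecast.** It gives 0.37 M target, 0.07 M substrate and 0.22 M product, the last in substrate counted. On the ratio it says “I assume that split holds”, where this reckoning lets the split move.

**The flask.** It gives 0.387 M target, 0.101 M substrate and 0.0880 M product, this last counted per product, so that it holds 0.176 M of substrate.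

    substrate + free catalyst ⇌ catalyst intermediate A (K = 1.90 L mol⁻¹, k = 0.0367 L mol⁻¹ s⁻¹)
    catalyst intermediate A → catalyst intermediate B (k = 0.0533 s⁻¹)
    catalyst intermediate B ⇌ free catalyst + target (K = 0.395 M, k = 0.217 s⁻¹)
    2 substrate → self-condensation product (k = 1.31 × 10⁻⁴ L mol⁻¹ s⁻¹)

The forward step into catalyst intermediate A uses substrate 2.7 times as fast as self-condensation at the start and 8.9 times at the asked time. For the whole charge, the crossover concentration gives 0.500 M target; at 20.0 h the flask holds 0.480 M.

**Second flask.** With 0.40 M of substrate and the same catalyst, the two constants give 0.0648 M substrate, 0.268 M target and 0.0336 M product. That flask gives 0.0582 M, 0.271 M and 0.0326 M.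

The data stem from a simulated flask for substances that don't exist.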